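**Plan**
- Retrosynthetic cuts: the aryl O–Si bond; the C5–propenyl bond (Suzuki); C3–CH3 traced back to C3–CO2Me; then the C3–C3a bond, opened by putting the ester carbon back into the ring as the C4 carbonyl of a 2-arylchroman-4-one (flavanone); last the flavanone C2–aryl bond (conjugate addition to a chromone).
- Forward order: the chromone (pyranone ring) is built from an o-hydroxyacetophenone, the aryl group is added at C2 to give the six-membered flavanone, and an oxidative 1,2-aryl shift contracts it to the 2,3-dihydrobenzofuran; ester to methyl, propenylation and desilylation finish the route.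
- Enabling feature: C3 of the dihydrofuran ring is bonded to the ring-fusion carbon C3a and to an exocyclic one-carbon group, next to the O1–C2(aryl) unit. This is the array left when C4a of a flavanone shifts from the carbonyl carbon C4 to C3 and C4 is pushed out of the ring.
- Stereochemistry: C2 (S) comes from a catalyst-controlled Rh 1,4-addition; C3 (S, trans) comes from the stereospecific ring contraction, controlled by C2, and trans is also the thermodynamically preferred arrangement.

Key step: step 6

Assumption: the facial sense of the Rh/ligand pair of step 5 on chromone 4 is fixed in a pilot run; the ligand antipode is taken if the (2R)-flavanone should form.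

Step 1
Reactants: 1 2'-hydroxy-3'-methoxyacetophenone
Product: 2 1-(5-bromo-2-hydroxy-3-methoxyphenyl)ethan-1-one
Conditions: NBS (1.05 equiv), MeCN, 0 °C to rt
Reagents that add atoms: N-bromosuccinimide, O=C1CCC(=O)N1Br
Why: Electrophilic aromatic bromination; the free phenol directs to its only open activated site, para to OH, both ortho positions being blocked by acetyl and methoxy.

Step 2
Reactants: 2 1-(5-bromo-2-hydroxy-3-methoxyphenyl)ethan-1-one
Product: 4 6-bromo-8-methoxy-4H-chromen-4-one, via enaminone 3 (not isolated)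
Conditions: DMF-DMA, toluene, 100 °C; then conc. HCl, CH2Cl2, 40 °C
Reagents that add atoms: N,N-dimethylformamide dimethyl acetal, COC(OC)N(C)C
Why: Standard enaminone chromone synthesis: condensation of the methyl ketone with the amide acetal, then acid-promoted intramolecular O-addition and elimination of dimethylamine.

Step 3
Reactants: 5 2,3-dimethoxyphenol
Product: 6 (2,3-dimethoxyphenoxy)triisopropylsilane
Conditions: TIPSCl, imidazole, DMF, rt
Reagents that add atoms: chlorotriisopropylsilane, CC(C)[Si](Cl)(C(C)C)C(C)C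
Why: Routine phenol silylation; the TIPS ether is chosen because it should tolerate acid, iodine(III), hydride and Suzuki base and can be removed without hydrogenation.

Step 4
Reactants: 6 (2,3-dimethoxyphenoxy)triisopropylsilane
Product: 8 [3,4-dimethoxy-5-(triisopropylsilyloxy)phenyl]boronic acid, via pinacol boronate 7 (not isolated)
Conditions: [Ir(OMe)(cod)]2 (1.5 mol %), dtbpy (3 mol %), B2pin2 (0.6 equiv), THF, 80 °C; then NaIO4, 1 M aq. HCl, THF/H2O, rt
Reagents that add atoms: bis(pinacolato)diboron, CC1(C)OB(OC1(C)C)B1OC(C)(C)C(C)(C)O1; water, O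
Why: Sterically controlled Ir-catalysed C–H borylation should select the only C–H without an ortho substituent (meta to both flanking oxygens), and one-pot periodate cleavage of the pinacol ester should give the boronic acid.

Step 5
Reactants: 4 6-bromo-8-methoxy-4H-chromen-4-one; 8 [3,4-dimethoxy-5-(triisopropylsilyloxy)phenyl]boronic acid
Product: 9 (2S)-6-bromo-8-methoxy-2-[3,4-dimethoxy-5-(triisopropylsilyloxy)phenyl]chroman-4-one
Conditions: [RhCl(C2H4)2]2 (2.5 mol %), enantiopure 1,2-bis(tert-butylsulfinyl)benzene (6 mol %), 8 (2.5 equiv), aq. K3PO4 (0.5 equiv), CH2Cl2, 40 °C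
Reagents that add atoms: none
Why: Rh(I)-catalysed asymmetric 1,4-addition (Hayashi–Miyaura) of an arylboronic acid to a chromone; the chiral ligand on the aryl–Rh species selects the enone face and sets C2 as S, and Rh(I) should leave the aryl bromide alone.

Step 6
Reactants: 9 (2S)-6-bromo-8-methoxy-2-[3,4-dimethoxy-5-(triisopropylsilyloxy)phenyl]chroman-4-one
Product: 12 methyl (2S,3S)-5-bromo-7-methoxy-2-[3,4-dimethoxy-5-(triisopropylsilyloxy)phenyl]-2,3-dihydro-1-benzofuran-3-carboxylate, via enol ether 10 (not isolated), via iodane 11 (not isolated)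
Conditions: PhI(OAc)2 (1.2 equiv), H2SO4 (cat.), HC(OMe)3, rt; aq. NaHCO3
Reagents that add atoms: trimethyl orthoformate, COC(OC)OC; (diacetoxyiodo)benzene, CC(=O)OI(OC(C)=O)c1ccccc1 (its atoms remain only in intermediate 11)
Why: In acidic trimethyl orthoformate the ketone should give the methyl enol ether 10, which iodine(III) attacks at C3 anti to the equatorial 2-aryl group to give the 2,3-trans diequatorial iodane 11; the annulated aryl carbon C4a, whose bond to C4 is antiperiplanar to C3–I, then shifts from C4 to C3 with loss of iodobenzene, and the dimethoxycarbenium ion at the extruded C4 collapses to the methyl ester. The closest known reaction type is the hypervalent-iodine or thallium(III) oxidative rearrangement of flavanones to trans-2-aryl-2,3-dihydrobenzofuran-3-carboxylates, a semipinacol-type ring contraction. The five-membered ring is not closed by a cyclisation; it arises from the six-membered pyranone by this 1,2-aryl shift (C3–C4a formed, C4–C4a broken), while the O1–C2 bond is never touched. C2 keeps the configuration set in step 5, and C3 is set trans to the aryl group because the migrating carbon enters with inversion opposite the iodane, which itself entered anti to the aryl group; trans is also the more stable ester epimer. The step needs migration of the annulated arene in preference to a shift of the 2-aryl group (isoflavone) or dehydrogenation (flavone): the diequatorial geometry of 11 places only the C4–C4a bond anti to the leaving group, and the ring oxygen ortho to C4a makes that carbon a good migrating group.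

Step 7
Reactants: 12 methyl (2S,3S)-5-bromo-7-methoxy-2-[3,4-dimethoxy-5-(triisopropylsilyloxy)phenyl]-2,3-dihydro-1-benzofuran-3-carboxylate
Product: 13 [(2S,3R)-5-bromo-7-methoxy-2-[3,4-dimethoxy-5-(triisopropylsilyloxy)phenyl]-2,3-dihydro-1-benzofuran-3-yl]methanol
Conditions: DIBAL-H (2.5 equiv), CH2Cl2, −78 to 0 °C; Rochelle salt
Reagents that add atoms: none
Why: Ester reduction with a non-basic aluminium hydride, which should spare the epimerisable C3–H, the aryl bromide and the silyl ether (the descriptor at C3 changes by priority only).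

Step 8
Reactants: 13 [(2S,3R)-5-bromo-7-methoxy-2-[3,4-dimethoxy-5-(triisopropylsilyloxy)phenyl]-2,3-dihydro-1-benzofuran-3-yl]methanol
Product: 14 [(2S,3R)-5-bromo-7-methoxy-2-[3,4-dimethoxy-5-(triisopropylsilyloxy)phenyl]-2,3-dihydro-1-benzofuran-3-yl]methyl 4-methylbenzenesulfonate
Conditions: TsCl, Et3N, DMAP (cat.), CH2Cl2, 0 °C to rt
Reagents that add atoms: p-toluenesulfonyl chloride, Cc1ccc(cc1)S(Cl)(=O)=O
Why: Routine sulfonylation of an unhindered primary alcohol to install a leaving group; no stereocentre is involved.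

Step 9
Reactants: 14 [(2S,3R)-5-bromo-7-methoxy-2-[3,4-dimethoxy-5-(triisopropylsilyloxy)phenyl]-2,3-dihydro-1-benzofuran-3-yl]methyl 4-methylbenzenesulfonate
Product: 15 (2S,3S)-5-bromo-7-methoxy-3-methyl-2-[3,4-dimethoxy-5-(triisopropylsilyloxy)phenyl]-2,3-dihydro-1-benzofuran
Conditions: LiEt3BH (2 equiv), THF, 0 °C to rt
Reagents that add atoms: none
Why: SN2 displacement of a primary tosylate by the strongly nucleophilic, weakly basic triethylborohydride should give the methyl group without touching either stereocentre, the aryl bromide or the silyl ether.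

Step 10
Reactants: 15 (2S,3S)-5-bromo-7-methoxy-3-methyl-2-[3,4-dimethoxy-5-(triisopropylsilyloxy)phenyl]-2,3-dihydro-1-benzofuran; 16 (E)-4,4,5,5-tetramethyl-2-(prop-1-en-1-yl)-1,3,2-dioxaborolane
Product: 17 triisopropyl{5-[(2S,3S)-7-methoxy-3-methyl-5-[(E)-prop-1-en-1-yl]-2,3-dihydro-1-benzofuran-2-yl]-2,3-dimethoxyphenoxy}silane
Conditions: Pd(dppf)Cl2·CH2Cl2 (5 mol %), K2CO3, 1,4-dioxane/H2O, 80 °C
Reagents that add atoms: none
Why: Suzuki–Miyaura coupling of the aryl bromide with an alkenylboronate proceeds with retention of alkene geometry, so the E-propenyl group is delivered directly.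

Step 11
Reactants: 17 triisopropyl{5-[(2S,3S)-7-methoxy-3-methyl-5-[(E)-prop-1-en-1-yl]-2,3-dihydro-1-benzofuran-2-yl]-2,3-dimethoxyphenoxy}silane
Product: 18 5-[(2S,3S)-7-methoxy-3-methyl-5-[(E)-prop-1-en-1-yl]-2,3-dihydro-1-benzofuran-2-yl]-2,3-dimethoxyphenol
Conditions: TBAF, AcOH (1:1), THF, 0 °C to rt
Reagents that add atoms: none
Why: Fluoride-induced desilylation of the aryl silyl ether, buffered with acetic acid so that the electron-rich phenol and styrene are not exposed to a free phenoxide/basic medium.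

**Compound list**
1 | 2'-hydroxy-3'-methoxyacetophenone | CC(=O)c1cccc(OC)c1O | starting material
2 | 1-(5-bromo-2-hydroxy-3-methoxyphenyl)ethan-1-one | CC(=O)c1cc(Br)cc(OC)c1O | intermediate
3 | (E)-1-(5-bromo-2-hydroxy-3-methoxyphenyl)-3-(dimethylamino)prop-2-en-1-one | CN(C)/C=C/C(=O)c1cc(Br)cc(OC)c1O | intermediate
4 | 6-bromo-8-methoxy-4H-chromen-4-one | O=c1ccoc2c(OC)cc(Br)cc12 | intermediate
5 | 2,3-dimethoxyphenol | COc1cccc(O)c1OC | starting material
6 | (2,3-dimethoxyphenoxy)triisopropylsilane | COc1cccc(O[Si](C(C)C)(C(C)C)C(C)C)c1OC | intermediate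
7 | 2-[3,4-dimethoxy-5-(triisopropylsilyloxy)phenyl]-4,4,5,5-tetramethyl-1,3,2-dioxaborolane | COc1cc(B2OC(C)(C)C(C)(C)O2)cc(O[Si](C(C)C)(C(C)C)C(C)C)c1OC | intermediate
8 | [3,4-dimethoxy-5-(triisopropylsilyloxy)phenyl]boronic acid | COc1cc(B(O)O)cc(O[Si](C(C)C)(C(C)C)C(C)C)c1OC | intermediate
9 | (2S)-6-bromo-8-methoxy-2-[3,4-dimethoxy-5-(triisopropylsilyloxy)phenyl]chroman-4-one | O=C1C[C@@H](c3cc(O[Si](C(C)C)(C(C)C)C(C)C)c(OC)c(OC)c3)Oc2c(OC)cc(Br)cc12 | intermediate
10 | (2S)-6-bromo-4,8-dimethoxy-2-[3,4-dimethoxy-5-(triisopropylsilyloxy)phenyl]-2H-chromene | COC1=C[C@@H](c3cc(O[Si](C(C)C)(C(C)C)C(C)C)c(OC)c(OC)c3)Oc2c(OC)cc(Br)cc12 | intermediate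
11 | (2R,3R)-3-[acetoxy(phenyl)-λ3-iodanyl]-6-bromo-4,4,8-trimethoxy-2-[3,4-dimethoxy-5-(triisopropylsilyloxy)phenyl]chromane (2,3-trans; C2 spatially as in 9, descriptor changed by priority only) | COC1(OC)[C@H](I(OC(C)=O)c4ccccc4)[C@@H](c3cc(O[Si](C(C)C)(C(C)C)C(C)C)c(OC)c(OC)c3)Oc2c(OC)cc(Br)cc12 | intermediate
12 | methyl (2S,3S)-5-bromo-7-methoxy-2-[3,4-dimethoxy-5-(triisopropylsilyloxy)phenyl]-2,3-dihydro-1-benzofuran-3-carboxylate (2,3-trans) | Brc1cc(OC)c2c(c1)[C@H](C(=O)OC)[C@@H](c1cc(O[Si](C(C)C)(C(C)C)C(C)C)c(OC)c(OC)c1)O2 | intermediate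
13 | [(2S,3R)-5-bromo-7-methoxy-2-[3,4-dimethoxy-5-(triisopropylsilyloxy)phenyl]-2,3-dihydro-1-benzofuran-3-yl]methanol | Brc1cc(OC)c2c(c1)[C@H](CO)[C@@H](c1cc(O[Si](C(C)C)(C(C)C)C(C)C)c(OC)c(OC)c1)O2 | intermediate
14 | [(2S,3R)-5-bromo-7-methoxy-2-[3,4-dimethoxy-5-(triisopropylsilyloxy)phenyl]-2,3-dihydro-1-benzofuran-3-yl]methyl 4-methylbenzenesulfonate | Brc1cc(OC)c2c(c1)[C@H](COS(=O)(=O)c1ccc(C)cc1)[C@@H](c1cc(O[Si](C(C)C)(C(C)C)C(C)C)c(OC)c(OC)c1)O2 | intermediate
15 | (2S,3S)-5-bromo-7-methoxy-3-methyl-2-[3,4-dimethoxy-5-(triisopropylsilyloxy)phenyl]-2,3-dihydro-1-benzofuran | Brc1cc(OC)c2c(c1)[C@H](C)[C@@H](c1cc(O[Si](C(C)C)(C(C)C)C(C)C)c(OC)c(OC)c1)O2 | intermediate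
16 | (E)-4,4,5,5-tetramethyl-2-(prop-1-en-1-yl)-1,3,2-dioxaborolane | C/C=C/B1OC(C)(C)C(C)(C)O1 | starting material
17 | triisopropyl{5-[(2S,3S)-7-methoxy-3-methyl-5-[(E)-prop-1-en-1-yl]-2,3-dihydro-1-benzofuran-2-yl]-2,3-dimethoxyphenoxy}silane | C/C=C/c1cc(OC)c2c(c1)[C@H](C)[C@@H](c1cc(O[Si](C(C)C)(C(C)C)C(C)C)c(OC)c(OC)c1)O2 | intermediate
18 | 5-[(2S,3S)-7-methoxy-3-methyl-5-[(E)-prop-1-en-1-yl]-2,3-dihydro-1-benzofuran-2-yl]-2,3-dimethoxyphenol | C/C=C/c1cc(OC)c2c(c1)[C@H](C)[C@@H](c1cc(O)c(OC)c(OC)c1)O2 | target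

**Step count**
Total: 11 steps. Longest linear sequence: 9 steps (steps 1, 2, 5, 6, 7, 8, 9, 10, 11).

**Steps most likely to fail**

Step 6. The oxidative rearrangement may be diverted: shift of the electron-rich 2-aryl group (isoflavone), dehydrogenation to the flavone, or acid-induced loss of the silyl group followed by phenol oxidation. The fallback sets out from 9 and comes back at 12 by a Wolff ring contraction. Heating 9 with DMF-DMA should give the (E)-3-[(dimethylamino)methylidene]flavanone F1. Diazo transfer from tosyl azide onto this enaminone (MeCN, rt) should give the 3-diazoflavanone F2 under neutral conditions. Irradiation of F2 in methanol (about 350 nm) should trigger the Wolff shift of the annulated aryl carbon to the carbene carbon, and methanol traps the ketene as a mixture of 12 and its 2,3-cis epimer, methyl (2S,3R)-ester F3. Catalytic NaOMe in MeOH at 0 °C to rt should funnel F3 into the more stable trans ester 12.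

Step 5. Enantiopurity may erode through reversible base-mediated oxa-Michael ring opening of the flavanone, and the hindered, electron-rich boronic acid may protodeboronate faster than it transmetalates. The fallback sets out from 2 and comes back at 9 by condensation and kinetic resolution. Commercial 3-hydroxy-4,5-dimethoxybenzaldehyde is silylated (TIPSCl, imidazole) to 3,4-dimethoxy-5-(triisopropylsilyloxy)benzaldehyde F4. Condensation of F4 with 2 (pyrrolidine, EtOH, reflux) should pass through the 2'-hydroxychalcone F5, which cyclises in situ to the racemic flavanone F6. Asymmetric transfer hydrogenation as a kinetic resolution (RuCl(p-cymene)(TsDPEN), the antipode that reduces the 2R ketone faster, HCO2H/Et3N, EtOAc, rt, stopped a little past half conversion) should leave (2S)-flavanone 9. It is separated by chromatography from the cis-(2R,4R)-flavan-4-ol F7; at most half of the material is usable.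

Step 9. E2 elimination of the β-branched tosylate to the exocyclic alkene, followed by aromatisation to a 3-methylbenzofuran, may compete with SN2 hydride delivery. The fallback sets out from 13 and comes back at 15 by a non-basic radical deoxygenation. Appel iodination (I2, PPh3, imidazole, CH2Cl2) should give the (2S,3S)-3-(iodomethyl) compound F8. Reduction with Bu3SnH (1.05 equiv, Et3B/air, toluene, rt) should give 15; the alkyl iodide is abstracted far faster than the aryl bromide, and the high stannane concentration outruns radical rearrangement.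

**Further compounds**
F1 | step 6 | (E)-3-[(dimethylamino)methylidene] derivative of 9 (C2 as in 9) | O=C1/C(=C/N(C)C)[C@@H](c3cc(O[Si](C(C)C)(C(C)C)C(C)C)c(OC)c(OC)c3)Oc2c(OC)cc(Br)cc12
F2 | step 6 | 3-diazo derivative of 9 (C2 as in 9) | O=C1C(=[N+]=[N-])[C@@H](c3cc(O[Si](C(C)C)(C(C)C)C(C)C)c(OC)c(OC)c3)Oc2c(OC)cc(Br)cc12
F3 | step 6 | methyl (2S,3R)-5-bromo-7-methoxy-2-[3,4-dimethoxy-5-(triisopropylsilyloxy)phenyl]-2,3-dihydro-1-benzofuran-3-carboxylate (2,3-cis) | Brc1cc(OC)c2c(c1)[C@@H](C(=O)OC)[C@@H](c1cc(O[Si](C(C)C)(C(C)C)C(C)C)c(OC)c(OC)c1)O2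
F4 | step 5 | 3,4-dimethoxy-5-(triisopropylsilyloxy)benzaldehyde | O=Cc1cc(O[Si](C(C)C)(C(C)C)C(C)C)c(OC)c(OC)c1
F5 | step 5 | (E)-1-(5-bromo-2-hydroxy-3-methoxyphenyl)-3-[3,4-dimethoxy-5-(triisopropylsilyloxy)phenyl]prop-2-en-1-one | O=C(/C=C/c1cc(O[Si](C(C)C)(C(C)C)C(C)C)c(OC)c(OC)c1)c1cc(Br)cc(OC)c1O
F6 | step 5 | racemic 6-bromo-8-methoxy-2-[3,4-dimethoxy-5-(triisopropylsilyloxy)phenyl]chroman-4-one | O=C1CC(c3cc(O[Si](C(C)C)(C(C)C)C(C)C)c(OC)c(OC)c3)Oc2c(OC)cc(Br)cc12
F7 | step 5 | (2R,4R)-6-bromo-8-methoxy-2-[3,4-dimethoxy-5-(triisopropylsilyloxy)phenyl]chroman-4-ol (2,4-cis) | O[C@@H]1C[C@H](c3cc(O[Si](C(C)C)(C(C)C)C(C)C)c(OC)c(OC)c3)Oc2c(OC)cc(Br)cc12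
F8 | step 9 | (2S,3S)-5-bromo-3-(iodomethyl)-7-methoxy-2-[3,4-dimethoxy-5-(triisopropylsilyloxy)phenyl]-2,3-dihydro-1-benzofuran | Brc1cc(OC)c2c(c1)[C@H](CI)[C@@H](c1cc(O[Si](C(C)C)(C(C)C)C(C)C)c(OC)c(OC)c1)O2
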